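You want E at the end of Wednesday's, Saturday's and Friday's flasks, and you have the green and ochre runs to go on.

| setting | green | ochre | Wednesday's | Saturday's | Friday's |
|---|---|---|---|---|---|
| Z | 0.20 M | 0.20 M | 0.20 M | 0.20 M | 0.20 M |
| G | 0.93 equiv | 2.2 equiv | 0.800 equiv | 1.50 equiv | 2.00 equiv |
| remark | run made earlier | run made earlier |  |  |  |
| time |  |  | 6.0 h | 6.0 h | 6.0 h |

- green (time / h: E / %): 0.417: 2; 0.833: 10; 1.33: 17; 1.50: 17; 2.00: 21; 2.50: 24; 3.00: 26
- ochre (time / h: E / %): 0.250: 13; 0.333: 20; 0.500: 25; 0.833: 39; 1.33: 52; 2.00: 65; 3.00: 70

(scatter of a reading: 1.5 percentage points)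

- percent here means Z units held: one J counts as two
- steps under discussion: G + D -> E; Z <-> L; Z + D -> J; Z + G -> D

1. amount of E at the end, in percent of the Z charged, for each flask in turn (Wednesday's, Saturday's, Friday's)

The ratio of E in the ochre run to E in the green run, read at one common time, shows how strongly E answers to the charge of G. At 3.00 h the logarithm of that ratio over the logarithm of the ratio of the G charges gives 1.15. Call this number s, the charge exponent, an apparent order in G at fixed time. At 0.833 h the same reading gives 1.58, higher than later, so as read s drifts down with time, though the green reading there carries a scatter of 1.5 percentage points.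

You need E at 6.0 h, so let each run's last slope fade evenly to nothing by then. That estimate puts green at 32.0% and ochre at 77.5%, which makes s 1.03, lower still. Scaling green by that s gives 27.4% for Wednesday's flask, 52.3% for Saturday's and 70.3% for Friday's.

The weak link is Wednesday's flask, whose charge lies below the green one, outside the span that s was read over. As a judgement I reforge it with the steeper early s, which gives 25.2%. The forecast stands at 22%, 52% and 72%, lower than mine on Wednesday's flask, and it calls itself “rough interpolations”.

The flasks give 22.8%, 57.2% and 75.7%.

    G + D → E (k = 0.00201 /M/s)
    Z ⇌ L (K = 1.08, k = 0.00227 /s)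
    Z + D → J (k = 0.00184 /M/s)
    Z + G → D (k = 0.00248 /M/s)

Scaled from the green reading with s as read at 3.00 h, E at 3.00 h comes to 21.9% in Wednesday's flask, which held 19.9%, and to 62.7% in Friday's, which held 66.0%. In Wednesday's flask at 0.556 h, Z was used by G 3.6 times as fast as by D, and D, each step taken net, was made 1.38 times as fast as it was used up, but at 6.00 h D was made at 0.327 of the rate it was used up.

The readings stem from a simulated flask for substances that don't exist; the scatter is artificial.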